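**Plan**

1. Retrosynthesis: the last cuts are the benzyl ether and the (S)-1-phenylethyl acetal (hydrogenolysis) and the CH2OH group (from CO2H). The seven-membered ring is then opened by excising CO2, which cuts the ring B C–O(ester) bond and the ring A C–C(=O) bond; the CO2H on the neighbouring ring B carbon is excised as a second CO2.
2. This leads to diaryl ether 17, with an iodide on ring A ortho to the ether oxygen and a 2-silylaryl triflate on ring B. The ether is cut (Ullmann) into bromophenol 3 and diiodobenzaldehyde 6.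
3. Enabling feature: on ring B the carbon bearing the ester oxygen and the carbon bearing CH2OH are ortho neighbours, the two ends of an aryne. The ester carbonyl sits on the ring A carbon ortho to the diaryl ether oxygen, so a ring A carboxylate made from CO2 can reach only the nearer aryne carbon (seven-membered ring) and leaves the anion on the carbon that must carry carbon.
4. Forward order: the two rings are joined as the ether, carbonylation closes the five-membered hydroxyphthalide ring on ring B, the aryne precursor is installed, and the key step closes the dioxepinone ring last.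
5. Stereochemistry: the only stereocentre, the lactol carbon, is fixed as the (R)-acetal of (S)-1-phenylethanol (epimers separated in step 7, wrong epimer recycled). It is released in the last step by hydrogenolysis of the O–CH(CH3)Ph bond, which breaks no bond to it.

Key step: step 12

Remark on the chemistry (assumption): the lactol carbon is a hemiacetal centre that can epimerise by ring–chain tautomerism. It is assumed to hold its configuration in neutral aprotic media, so it is unveiled only in the last step and the product is handled without acid, base or protic solvent.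

**Route**

Step 1
Reactants: 1 2,5-dimethylbenzene-1,3-diol
Product: 2 4-bromo-2,5-dimethylbenzene-1,3-diol
Conditions: NBS (1.0 equiv), MeCN/CH2Cl2, −40 °C → 0 °C
Reagents that add atoms: N-bromosuccinimide, O=C1CCC(=O)N1Br
Why: Electrophilic aromatic bromination; the two open ring positions of the symmetric resorcinol are equivalent, so the site is unambiguous, and one equivalent of NBS at low temperature should limit dibromination.

Step 2
Reactants: 2 4-bromo-2,5-dimethylbenzene-1,3-diol
Product: 3 2-bromo-5-methoxy-3,6-dimethylphenol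
Conditions: MeI (1.0 equiv), K2CO3 (1.0 equiv), acetone, rt
Reagents that add atoms: iodomethane, CI
Why: Williamson O-methylation; the hydroxyl flanked by bromine and methyl is hindered and hydrogen-bonded to bromine, so the hydroxyl para to bromine should be alkylated first, as in the selective mono-alkylation of 4-bromoresorcinol.

Step 3
Reactants: 4 3,5-dihydroxybenzaldehyde
Product: 5 3,5-bis(methoxymethoxy)benzaldehyde
Conditions: MOMCl, iPr2NEt, CH2Cl2, 0 °C → rt
Reagents that add atoms: chloromethyl methyl ether, COCCl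
Why: Standard MOM protection of both phenols, needed because free phenols on this ring would compete in the later copper-catalysed ether synthesis.

Step 4
Reactants: 5 3,5-bis(methoxymethoxy)benzaldehyde
Product: 6 2,6-diiodo-3,5-bis(methoxymethoxy)benzaldehyde
Conditions: NIS (2.3 equiv), TFA (cat.), MeCN, rt → 40 °C
Reagents that add atoms: N-iodosuccinimide, O=C1CCC(=O)N1I
Why: Electrophilic aromatic iodination at the two equivalent positions ortho to the formyl group, each ortho and para to an alkoxy group; the position between the two alkoxy groups is the most hindered and should stay free.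

Step 5
Reactants: 3 2-bromo-5-methoxy-3,6-dimethylphenol; 6 2,6-diiodo-3,5-bis(methoxymethoxy)benzaldehyde
Product: 7 2-(2-bromo-5-methoxy-3,6-dimethylphenoxy)-6-iodo-3,5-bis(methoxymethoxy)benzaldehyde
Conditions: CuI (20 mol%), picolinic acid (40 mol%), K3PO4, DMSO, 90 °C; 6 in twofold excess
Reagents that add atoms: none
Why: Ullmann-type copper-catalysed diaryl ether synthesis; the ortho formyl group accelerates coupling of the iodide, the aryl iodide should react in preference to the electron-rich ring A bromide, and the excess of symmetric 6 favours mono-coupling.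

Step 6
Reactants: 7 2-(2-bromo-5-methoxy-3,6-dimethylphenoxy)-6-iodo-3,5-bis(methoxymethoxy)benzaldehyde
Product: 9 4-(2-bromo-5-methoxy-3,6-dimethylphenoxy)-3,5,7-trihydroxy-2-benzofuran-1(3H)-one (racemic lactol), via bis-MOM hydroxyphthalide 8 (not isolated)
Conditions: Pd(OAc)2 (5 mol%), Xantphos, CO (1 atm), H2O, Et3N, DMF, 70 °C; then 3 M HCl, THF, 50 °C
Reagents that add atoms: carbon monoxide, [C-]#[O+]; water, O
Why: Palladium-catalysed hydroxycarbonylation of the aryl iodide (selective over the aryl bromide) gives the 2-formylbenzoic acid, which closes to the 3-hydroxyphthalide ring, and aqueous acid then hydrolyses both MOM acetals.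

Step 7
Reactants: 9 4-(2-bromo-5-methoxy-3,6-dimethylphenoxy)-3,5,7-trihydroxy-2-benzofuran-1(3H)-one; 10 (S)-1-phenylethanol
Product: 11 (3R)-4-(2-bromo-5-methoxy-3,6-dimethylphenoxy)-5,7-dihydroxy-3-[(1S)-1-phenylethoxy]-2-benzofuran-1(3H)-one
Conditions: CSA (10 mol%), toluene, 4 Å MS, 60 °C; chromatographic separation of the C3 epimers
Reagents that add atoms: none
Why: Acid-catalysed acetalisation of the lactol (pseudo-ester formation) under equilibrium control should give both C3 epimers; the (3R) epimer is isolated and the (3S) epimer is recycled by re-equilibration, so the configuration of the future lactol carbon is set here by separation against the (S) auxiliary.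

Step 8
Reactants: 11 (3R)-4-(2-bromo-5-methoxy-3,6-dimethylphenoxy)-5,7-dihydroxy-3-[(1S)-1-phenylethoxy]-2-benzofuran-1(3H)-one
Product: 12 (3R)-6-bromo-4-(2-bromo-5-methoxy-3,6-dimethylphenoxy)-5,7-dihydroxy-3-[(1S)-1-phenylethoxy]-2-benzofuran-1(3H)-one
Conditions: NBS (1.0 equiv), CH2Cl2, −40 °C → 0 °C
Reagents that add atoms: N-bromosuccinimide, O=C1CCC(=O)N1Br
Why: Electrophilic aromatic bromination of the free resorcinol-type ring at its only open position, between the two hydroxyls; the non-phenolic ring A, with one hindered position left, should react much more slowly with NBS.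

Step 9
Reactants: 12 (3R)-6-bromo-4-(2-bromo-5-methoxy-3,6-dimethylphenoxy)-5,7-dihydroxy-3-[(1S)-1-phenylethoxy]-2-benzofuran-1(3H)-one
Product: 15 (3R)-5,7-dihydroxy-4-(2-iodo-5-methoxy-3,6-dimethylphenoxy)-3-[(1S)-1-phenylethoxy]-6-(trimethylsilyl)-2-benzofuran-1(3H)-one, via bis-TMS ether 13 (not isolated), via dilithio silyl phenoxide 14 (not isolated)
Conditions: HMDS (neat), 80 °C, then evaporation; n-BuLi (2.2 equiv), THF, −100 → −78 °C; ICH2CH2I, −78 °C; aq. NH4Cl
Reagents that add atoms: hexamethyldisilazane, C[Si](C)(C)N[Si](C)(C)C; 1,2-diiodoethane, ICCI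
Why: Silylation, bromine–lithium exchange and retro-Brook (1,3 O-to-C) silyl migration on ring B is the standard entry to 2-silylphenols; the second equivalent of n-BuLi exchanges the ring A bromide, and that aryllithium is returned as the iodide by 1,2-diiodoethane, giving the handle for the later magnesium exchange.

Step 10
Reactants: 15 (3R)-5,7-dihydroxy-4-(2-iodo-5-methoxy-3,6-dimethylphenoxy)-3-[(1S)-1-phenylethoxy]-6-(trimethylsilyl)-2-benzofuran-1(3H)-one
Product: 16 (3R)-7-hydroxy-4-(2-iodo-5-methoxy-3,6-dimethylphenoxy)-1-oxo-3-[(1S)-1-phenylethoxy]-6-(trimethylsilyl)-1,3-dihydro-2-benzofuran-5-yl trifluoromethanesulfonate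
Conditions: Tf2O (1.05 equiv), pyridine, CH2Cl2, −40 → 0 °C
Reagents that add atoms: trifluoromethanesulfonic anhydride, O=S(=O)(OS(=O)(=O)C(F)(F)F)C(F)(F)F
Why: Selective O-sulfonylation of the phenol para to the lactone carbonyl; the other hydroxyl is deactivated by its hydrogen bond to that carbonyl, as in the mono-triflation of 2-silylresorcinols.

Step 11
Reactants: 16 (3R)-7-hydroxy-4-(2-iodo-5-methoxy-3,6-dimethylphenoxy)-1-oxo-3-[(1S)-1-phenylethoxy]-6-(trimethylsilyl)-1,3-dihydro-2-benzofuran-5-yl trifluoromethanesulfonate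
Product: 17 (3R)-7-(benzyloxy)-4-(2-iodo-5-methoxy-3,6-dimethylphenoxy)-1-oxo-3-[(1S)-1-phenylethoxy]-6-(trimethylsilyl)-1,3-dihydro-2-benzofuran-5-yl trifluoromethanesulfonate
Conditions: BnOH, PPh3, DIAD, THF, 0 °C → rt
Reagents that add atoms: benzyl alcohol, OCc1ccccc1
Why: Mitsunobu O-benzylation under neutral conditions, which avoids base-triggered loss of the silyl triflate and masks the phenol that would otherwise quench the organomagnesium and aryl anion of the next step.

Step 12
Reactants: 17 (3R)-7-(benzyloxy)-4-(2-iodo-5-methoxy-3,6-dimethylphenoxy)-1-oxo-3-[(1S)-1-phenylethoxy]-6-(trimethylsilyl)-1,3-dihydro-2-benzofuran-5-yl trifluoromethanesulfonate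
Product: 22 (1R)-4-(benzyloxy)-10-methoxy-8,11-dimethyl-3,7-dioxo-1-[(1S)-1-phenylethoxy]-1,3-dihydro-7H-isobenzofuro[4,5-b][1,4]benzodioxepine-5-carboxylic acid, via arylmagnesium chloride 18 (not isolated), via chloromagnesium carboxylate 19 (not isolated), via aryne carboxylate 20 (not isolated), via cyclised arylmagnesium 21 (not isolated)
Conditions: iPrMgCl·LiCl (1.1 equiv), THF, −20 → 0 °C; CO2 (1 atm), −20 → 0 °C; then KF, 18-crown-6, THF (0.01 M), CO2 (1 atm), 0 °C → rt; aq. citric acid
Reagents that add atoms: carbon dioxide, O=C=O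
Why: Proposed new method: iodine–magnesium exchange at the ring A carbon ortho to the ether oxygen gives 18, which captures CO2 to give carboxylate 19; fluoride then strips the silyl group and expels triflate to give aryne 20, the carboxylate oxygen adds to the nearer aryne carbon, and the resulting aryl anion 21 on the adjacent carbon takes up a second CO2, so the ring A C–C(=O) bond and the ring B C–O bond arise in one flask. The closest known reaction types are the three-component coupling of arynes with amines and CO2, the O-arylation of carboxylic acids by arynes and the carboxylation of aryl Grignard reagents. The seven-membered dioxepinone ring closes by 7-exo-dig attack of oxygen on the aryne, the second aryne carbon lying outside the new ring. No stereocentre is formed and the acetal carbon is untouched by the fluoride conditions. The step needs attack at the aryne carbon next to the diaryl ether oxygen and not at the one next to the benzyloxy group: the two flanking oxygens polarise the triple bond in opposite senses and leave little intrinsic bias, so the tether decides, because only the nearer carbon can be reached through a seven-membered ring, and the anion then sits between the inductively stabilising benzyloxy and ester oxygens. Carboxylation must precede aryne formation, which the orthogonal triggers (Grignard exchange, then fluoride) secure; a 1,3-acyl shift of the aryl anion onto the new ester is blocked because it would need a meta-bridged tricycle, and high dilution suppresses intermolecular capture.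

Step 13
Reactants: 22 (1R)-4-(benzyloxy)-10-methoxy-8,11-dimethyl-3,7-dioxo-1-[(1S)-1-phenylethoxy]-1,3-dihydro-7H-isobenzofuro[4,5-b][1,4]benzodioxepine-5-carboxylic acid
Product: 23 (1R)-4-(benzyloxy)-5-(hydroxymethyl)-10-methoxy-8,11-dimethyl-1-[(1S)-1-phenylethoxy]-7H-isobenzofuro[4,5-b][1,4]benzodioxepine-3,7(1H)-dione
Conditions: BH3·THF, THF, 0 °C → rt; aqueous work-up
Reagents that add atoms: none
Why: Chemoselective borane reduction of a carboxylic acid; the acid reacts through an acyloxyborane far faster than the aryl ester, the lactone acetal or the ethers.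

Step 14
Reactants: 23 (1R)-4-(benzyloxy)-5-(hydroxymethyl)-10-methoxy-8,11-dimethyl-1-[(1S)-1-phenylethoxy]-7H-isobenzofuro[4,5-b][1,4]benzodioxepine-3,7(1H)-dione
Product: 24 (1R)-1,4-dihydroxy-5-(hydroxymethyl)-10-methoxy-8,11-dimethyl-7H-isobenzofuro[4,5-b][1,4]benzodioxepine-3,7(1H)-dione (CNP0321962.1)
Conditions: H2 (1 atm), 10% Pd/C, EtOAc, rt
Reagents that add atoms: none
Why: Hydrogenolysis cleaves the aryl benzyl ether and the benzylic O–CH(CH3)Ph bond of the acetal; no bond to the lactol carbon is broken, so the (R) configuration set in step 7 is carried over, and the neutral aprotic medium avoids ring–chain epimerisation.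

**Compound list**

1 | 2,5-dimethylbenzene-1,3-diol | Cc1cc(O)c(C)c(O)c1 | starting material
2 | 4-bromo-2,5-dimethylbenzene-1,3-diol | Cc1cc(O)c(C)c(O)c1Br | intermediate
3 | 2-bromo-5-methoxy-3,6-dimethylphenol | COc1cc(C)c(Br)c(O)c1C | intermediate
4 | 3,5-dihydroxybenzaldehyde | O=Cc1cc(O)cc(O)c1 | starting material
5 | 3,5-bis(methoxymethoxy)benzaldehyde | COCOc1cc(C=O)cc(OCOC)c1 | intermediate
6 | 2,6-diiodo-3,5-bis(methoxymethoxy)benzaldehyde | COCOc1cc(OCOC)c(I)c(C=O)c1I | intermediate
7 | 2-(2-bromo-5-methoxy-3,6-dimethylphenoxy)-6-iodo-3,5-bis(methoxymethoxy)benzaldehyde | COc1cc(C)c(Br)c(Oc2c(OCOC)cc(OCOC)c(I)c2C=O)c1C | intermediate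
8 | 4-(2-bromo-5-methoxy-3,6-dimethylphenoxy)-3-hydroxy-5,7-bis(methoxymethoxy)-2-benzofuran-1(3H)-one (racemic; ring-closed form of the 2-formylbenzoic acid; not isolated) | COc1cc(C)c(Br)c(Oc2c(OCOC)cc(OCOC)c3C(=O)OC(O)c23)c1C | intermediate
9 | 4-(2-bromo-5-methoxy-3,6-dimethylphenoxy)-3,5,7-trihydroxy-2-benzofuran-1(3H)-one (racemic lactol) | COc1cc(C)c(Br)c(Oc2c(O)cc(O)c3C(=O)OC(O)c23)c1C | intermediate
10 | (S)-1-phenylethanol | C[C@H](O)c1ccccc1 | starting material
11 | (3R)-4-(2-bromo-5-methoxy-3,6-dimethylphenoxy)-5,7-dihydroxy-3-[(1S)-1-phenylethoxy]-2-benzofuran-1(3H)-one | COc1cc(C)c(Br)c(Oc2c(O)cc(O)c3C(=O)O[C@@H](O[C@@H](C)c4ccccc4)c23)c1C | intermediate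
12 | (3R)-6-bromo-4-(2-bromo-5-methoxy-3,6-dimethylphenoxy)-5,7-dihydroxy-3-[(1S)-1-phenylethoxy]-2-benzofuran-1(3H)-one | COc1cc(C)c(Br)c(Oc2c(O)c(Br)c(O)c3C(=O)O[C@@H](O[C@@H](C)c4ccccc4)c23)c1C | intermediate
13 | (3R)-6-bromo-4-(2-bromo-5-methoxy-3,6-dimethylphenoxy)-3-[(1S)-1-phenylethoxy]-5,7-bis(trimethylsilyloxy)-2-benzofuran-1(3H)-one (not isolated) | COc1cc(C)c(Br)c(Oc2c(O[Si](C)(C)C)c(Br)c(O[Si](C)(C)C)c3C(=O)O[C@@H](O[C@@H](C)c4ccccc4)c23)c1C | intermediate
14 | dilithio species after retro-Brook shift: ring A aryllithium, C6-trimethylsilyl, lithium C5-phenoxide, C7-trimethylsilyloxy (drawn as the O5-lithium isomer; silyl migration from O7 gives the regioisomeric phenoxide and both give 15; not isolated) | COc1cc(C)c([Li])c(Oc2c(O[Li])c([Si](C)(C)C)c(O[Si](C)(C)C)c3C(=O)O[C@@H](O[C@@H](C)c4ccccc4)c23)c1C | intermediate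
15 | (3R)-5,7-dihydroxy-4-(2-iodo-5-methoxy-3,6-dimethylphenoxy)-3-[(1S)-1-phenylethoxy]-6-(trimethylsilyl)-2-benzofuran-1(3H)-one | COc1cc(C)c(I)c(Oc2c(O)c([Si](C)(C)C)c(O)c3C(=O)O[C@@H](O[C@@H](C)c4ccccc4)c23)c1C | intermediate
16 | (3R)-7-hydroxy-4-(2-iodo-5-methoxy-3,6-dimethylphenoxy)-1-oxo-3-[(1S)-1-phenylethoxy]-6-(trimethylsilyl)-1,3-dihydro-2-benzofuran-5-yl trifluoromethanesulfonate | COc1cc(C)c(I)c(Oc2c(OS(=O)(=O)C(F)(F)F)c([Si](C)(C)C)c(O)c3C(=O)O[C@@H](O[C@@H](C)c4ccccc4)c23)c1C | intermediate
17 | (3R)-7-(benzyloxy)-4-(2-iodo-5-methoxy-3,6-dimethylphenoxy)-1-oxo-3-[(1S)-1-phenylethoxy]-6-(trimethylsilyl)-1,3-dihydro-2-benzofuran-5-yl trifluoromethanesulfonate | COc1cc(C)c(I)c(Oc2c(OS(=O)(=O)C(F)(F)F)c([Si](C)(C)C)c(OCc5ccccc5)c3C(=O)O[C@@H](O[C@@H](C)c4ccccc4)c23)c1C | intermediate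
18 | arylmagnesium chloride: 17 with MgCl in place of iodine (not isolated) | COc1cc(C)c([Mg]Cl)c(Oc2c(OS(=O)(=O)C(F)(F)F)c([Si](C)(C)C)c(OCc5ccccc5)c3C(=O)O[C@@H](O[C@@H](C)c4ccccc4)c23)c1C | intermediate
19 | chloromagnesium 2-{[(3R)-7-(benzyloxy)-1-oxo-3-[(1S)-1-phenylethoxy]-5-(trifluoromethanesulfonyloxy)-6-(trimethylsilyl)-1,3-dihydro-2-benzofuran-4-yl]oxy}-4-methoxy-3,6-dimethylbenzoate (not isolated) | COc1cc(C)c(C(=O)O[Mg]Cl)c(Oc2c(OS(=O)(=O)C(F)(F)F)c([Si](C)(C)C)c(OCc5ccccc5)c3C(=O)O[C@@H](O[C@@H](C)c4ccccc4)c23)c1C | intermediate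
20 | aryne carboxylate: 19 after loss of the silyl group and triflate, with a C5–C6 triple bond in the benzofuranone ring (not isolated) | COc1cc(C)c(C(=O)O[Mg]Cl)c(OC2=C3C(=C(OCc5ccccc5)C#C2)C(=O)O[C@H]3O[C@@H](C)c4ccccc4)c1C | intermediate
21 | cyclised arylmagnesium: the depsidone of 22 with MgCl in place of CO2H (not isolated) | COc1cc(C)c2c(c1C)Oc1c(c([Mg]Cl)c(OCc4ccccc4)c3c1[C@H](O[C@@H](C)c5ccccc5)OC3=O)OC2=O | intermediate
22 | (1R)-4-(benzyloxy)-10-methoxy-8,11-dimethyl-3,7-dioxo-1-[(1S)-1-phenylethoxy]-1,3-dihydro-7H-isobenzofuro[4,5-b][1,4]benzodioxepine-5-carboxylic acid | COc1cc(C)c2c(c1C)Oc1c(c(C(=O)O)c(OCc4ccccc4)c3c1[C@H](O[C@@H](C)c5ccccc5)OC3=O)OC2=O | intermediate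
23 | (1R)-4-(benzyloxy)-5-(hydroxymethyl)-10-methoxy-8,11-dimethyl-1-[(1S)-1-phenylethoxy]-7H-isobenzofuro[4,5-b][1,4]benzodioxepine-3,7(1H)-dione | COc1cc(C)c2c(c1C)Oc1c(c(CO)c(OCc4ccccc4)c3c1[C@H](O[C@@H](C)c5ccccc5)OC3=O)OC2=O | intermediate
24 | (1R)-1,4-dihydroxy-5-(hydroxymethyl)-10-methoxy-8,11-dimethyl-7H-isobenzofuro[4,5-b][1,4]benzodioxepine-3,7(1H)-dione | COc1cc(C)c2c(c1C)Oc1c(c(CO)c(O)c3c1[C@H](O)OC3=O)OC2=O | target

**Summary**

Total step count: 14. Longest linear sequence: 12 steps (from 4, steps 3 to 14).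

Steps most likely to fail:

Step 12 (key step). The carboxylate may be captured intermolecularly, the aryne may be consumed by fluoride or solvent, or the aryl anion may be protonated before it takes up CO2. Fallback, setting out from 11 and coming back at 24: the lactone is closed by acylation instead of aryne capture. Compound 11 is deprotonated at both phenols (NaH, THF), subjected to bromine–lithium exchange (n-BuLi, −78 °C) and quenched with CO2 to give 2-{[(3R)-5,7-dihydroxy-1-oxo-3-[(1S)-1-phenylethoxy]-1,3-dihydro-2-benzofuran-4-yl]oxy}-4-methoxy-3,6-dimethylbenzoic acid F1. DCC-mediated lactonisation onto the neighbouring phenol, the classical depsidone closure, gives (1R)-4-hydroxy-10-methoxy-8,11-dimethyl-1-[(1S)-1-phenylethoxy]-7H-isobenzofuro[4,5-b][1,4]benzodioxepine-3,7(1H)-dione F2. Magnesium-mediated ortho-formylation (MgCl2, Et3N, paraformaldehyde, MeCN) at the only open position next to the phenol gives the 5-carbaldehyde F3, and NaBH4 at 0 °C gives the 5-(hydroxymethyl) phenol F4. F4 rejoins the route at 24 under the conditions of step 14, where only the acetal auxiliary has to be cleaved.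

Step 5. C–O bond formation at a centre with four ortho substituents may be slow, with protodeiodination of 6 and self-coupling through the ring A bromide competing. Fallback, setting out from 1 and 6 and coming back at 7: the coupling is run before ring A carries bromine. 2,5-Dimethylbenzene-1,3-diol 1 and 6 are coupled under the same copper catalysis, now with only three ortho substituents and no competing C–Br bond, to give 2-(3-hydroxy-2,5-dimethylphenoxy)-6-iodo-3,5-bis(methoxymethoxy)benzaldehyde F5. Both partners are symmetric and difunctional, so this coupling is statistical and the mono-ether has to be separated from bis-coupled material. Bromination para to the free phenol (Bu4NBr3, CH2Cl2) gives 2-(2-bromo-5-hydroxy-3,6-dimethylphenoxy)-6-iodo-3,5-bis(methoxymethoxy)benzaldehyde F6, and O-methylation (MeI, K2CO3, acetone) gives 7.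

Step 14. Over-reduction of the benzylic C–O bonds (hydroxymethyl group or lactol ring) or epimerisation of the released lactol may occur on the catalyst. Fallback, setting out from 23 and coming back at 24: hydrogenolysis is avoided and the configuration is secured by resolution. Mild aqueous acid (1 M HCl, THF, 40 °C) hydrolyses the acetal of 23 to racemic 4-(benzyloxy)-1-hydroxy-5-(hydroxymethyl)-10-methoxy-8,11-dimethyl-7H-isobenzofuro[4,5-b][1,4]benzodioxepine-3,7(1H)-dione F7. Chelation-controlled debenzylation ortho to the lactone carbonyl (MgBr2·OEt2, toluene/Et2O) gives racemic 1,4-dihydroxy-5-(hydroxymethyl)-10-methoxy-8,11-dimethyl-7H-isobenzofuro[4,5-b][1,4]benzodioxepine-3,7(1H)-dione F8. Preparative chromatography on a chiral stationary phase with a neutral eluent then delivers 24.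

**Further compounds**

F1 | step 12 | 2-{[(3R)-5,7-dihydroxy-1-oxo-3-[(1S)-1-phenylethoxy]-1,3-dihydro-2-benzofuran-4-yl]oxy}-4-methoxy-3,6-dimethylbenzoic acid | COc1cc(C)c(C(=O)O)c(Oc2c(O)cc(O)c3C(=O)O[C@@H](O[C@@H](C)c4ccccc4)c23)c1C
F2 | step 12 | (1R)-4-hydroxy-10-methoxy-8,11-dimethyl-1-[(1S)-1-phenylethoxy]-7H-isobenzofuro[4,5-b][1,4]benzodioxepine-3,7(1H)-dione | COc1cc(C)c2c(c1C)Oc1c(cc(O)c3c1[C@H](O[C@@H](C)c5ccccc5)OC3=O)OC2=O
F3 | step 12 | (1R)-4-hydroxy-10-methoxy-8,11-dimethyl-3,7-dioxo-1-[(1S)-1-phenylethoxy]-1,3-dihydro-7H-isobenzofuro[4,5-b][1,4]benzodioxepine-5-carbaldehyde | COc1cc(C)c2c(c1C)Oc1c(c(C=O)c(O)c3c1[C@H](O[C@@H](C)c5ccccc5)OC3=O)OC2=O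
F4 | step 12 | (1R)-4-hydroxy-5-(hydroxymethyl)-10-methoxy-8,11-dimethyl-1-[(1S)-1-phenylethoxy]-7H-isobenzofuro[4,5-b][1,4]benzodioxepine-3,7(1H)-dione | COc1cc(C)c2c(c1C)Oc1c(c(CO)c(O)c3c1[C@H](O[C@@H](C)c5ccccc5)OC3=O)OC2=O
F5 | step 5 | 2-(3-hydroxy-2,5-dimethylphenoxy)-6-iodo-3,5-bis(methoxymethoxy)benzaldehyde | Cc1cc(O)c(C)c(Oc2c(OCOC)cc(OCOC)c(I)c2C=O)c1
F6 | step 5 | 2-(2-bromo-5-hydroxy-3,6-dimethylphenoxy)-6-iodo-3,5-bis(methoxymethoxy)benzaldehyde | Cc1cc(O)c(C)c(Oc2c(OCOC)cc(OCOC)c(I)c2C=O)c1Br
F7 | step 14 | 4-(benzyloxy)-1-hydroxy-5-(hydroxymethyl)-10-methoxy-8,11-dimethyl-7H-isobenzofuro[4,5-b][1,4]benzodioxepine-3,7(1H)-dione (racemic) | COc1cc(C)c2c(c1C)Oc1c(c(CO)c(OCc4ccccc4)c3c1C(O)OC3=O)OC2=O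
F8 | step 14 | 1,4-dihydroxy-5-(hydroxymethyl)-10-methoxy-8,11-dimethyl-7H-isobenzofuro[4,5-b][1,4]benzodioxepine-3,7(1H)-dione (racemic) | COc1cc(C)c2c(c1C)Oc1c(c(CO)c(O)c3c1C(O)OC3=O)OC2=O
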